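The single-handed catalyst joins the coupling partner to each substrate at its own rate, and I reckoned how far each substrate had gone at the end of the run.

    coupling partner + catalyst + left-handed substrate → catalyst + left-handed product (k1 = 0.0021 /M²/s)
    coupling partner + catalyst + right-handed substrate → catalyst + right-handed product (k2 = 8.8 × 10⁻⁴ /M²/s)
    coupling partner → decomposed reagent (k3 = 1.2 × 10⁻⁵ /s)

- red: left-handed substrate 1.1 M; coupling partner 1.20 M; catalyst 160 mM; right-handed substrate 1.1 M; time 80 min
- violet: left-handed substrate 1.1 M; coupling partner 1.80 M; catalyst 160 mM; right-handed substrate 1.1 M; time 80 min

- catalyst is single-handed; left-handed substrate and right-handed substrate are mirror images of each other, charged as a racemate, each of them at the stated concentration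
- run time (red): 80 min

* which of these there is most of at the end, counted by the substrate in it, red (left-handed product / right-handed substrate / left-handed substrate / right-handed product)
* which of these there is most of at the end, counted by the substrate in it, violet (left-handed product / right-handed substrate / left-handed substrate / right-handed product)
* the largest of these amounts at the end, in percent of the left-handed substrate and right-handed substrate together charged, red
* the largest of these amounts at the end, in percent of the left-handed substrate and right-handed substrate together charged, violet

1. Let x_L and x_R be the fractions of left-handed and right-handed substrate remaining, B the coupling partner and C the catalyst. Both couplings share B and C, so ln x_L = s·ln x_R, where s = k1/k2 is the selectivity factor, 2.39. With the two rate constants fixed, each setting therefore moves a flask along one line.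

2. Coupling partner: I replaced the curve of B by its mean m, taking B as decaying at a = (k1+k2)·C·c, with c the charge of one substrate, so a = 0.0315 /min. Then m = B₀(1−e^(−at))/(at), or 0.438 M for red and 0.657 M for violet, and x_R = exp(−k2·C·m·t).

3. Catalyst and time: the exponent contains the factor 1−e^(−at), already 91.9% here. By hand, raising either adds little, while B₀ scales the exponent directly.

4. For red I got right-handed substrate 74.4% of its charge, or 37.2% of both substrates, against left-handed product 25.3%. For violet, with x_R = 64.1%, I got 32.0% against 32.7%. My curve holds the substrates at their charge, so I expected m to run low, which favours left-handed product in violet.

5. The forecast gave right-handed substrate at 35.1% for red and left-handed product at 37.5% for violet, and of red it said: “The partner runs short, so unreacted right-handed substrate is largest”. It named the same leaders as I did, with different percentages.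

6. The simulation gave right-handed substrate at 35.1% for red and left-handed product at 37.5% for violet. Red's reading implies m = 0.523 M, against my 0.438 M. Each moved alone by a factor of 1.3 up or down in red, the settings shifted the right-handed substrate at the end in this order: coupling partner (4.3 points), then catalyst (1.5 points), then time (1.4 points).

7. Violet holds less right-handed substrate than red because of its larger coupling partner charge: with that difference taken away, so that violet is run at red's charge of coupling partner, its 28.0% becomes 35.1%. In red, 70% of right-handed substrate remaining, raised to s, gives 43.0% for left-handed substrate, and the flask kept 43%. The neighbouring flask with 0.64 M of catalyst kept 37% of its right-handed substrate, so s gives 9.15%, and it kept 9.2% of its left-handed substrate.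

(All constants are invented.)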